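## Structural features

The target 16 is a flavanone: ring A is fused to a dihydropyranone (ring C, a chroman-4-one), and C2 carries a para-oxygenated phenyl group (ring B). C2 is the only stereocentre. It is S, benzylic to ring B, bonded to the ring oxygen O1, and has no stereogenic neighbour. Ring A bears a free phenol at C7, para to the C4 carbonyl. Ring B bears at C4′ a (2E)-3,7-dimethylocta-2,6-dienyl (geranyl) ether, an allylic aryl ether with two trisubstituted alkenes. Two elements are fragile. The β-aryloxy ketone O1–C2–C3–C4=O opens to a chalcone under base (more slowly under acid) and so erases C2. The geranyl ether does not tolerate hydrogenation, boranes, strong acid or hydride-abstracting oxidants. The real difficulty is therefore to keep one configurationally labile centre enantiopure while two phenols are told apart. The plan exploits the flavan oxidation level, where C4 is a methylene on C4a of ring A, para to the C7 oxygen and ortho to the O1-bearing C8a. It is then the best hydride donor in the molecule and can be turned into the carbonyl after C2 has been fixed.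

## Logic of the disconnections

16 to 15. The O7–Si bond is cut, so that backwards a silyl group sits on O7. The C7 phenol is the more acidic phenol of 16 and would be alkylated first, so it must stay masked until O4′ carries its chain. The gain is that the two phenols become distinguishable. The forward step must cleave Si–O without base (ring C would open) and without strong acid (the allylic ether would ionise).

15 to 13 and 14. The ether bond O4′–C1″ is cut. The diene would not survive the hydrogenation, the borane and the quinone oxidant used earlier, so it is attached late. The gain is a C10 unit taken unchanged from 14. The forward step must etherify a phenol under non-basic conditions and at the primary allylic carbon only.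

13 to 12. The acyl C–O bond at O4′ is cut, so that backwards an acetyl group sits on O4′. The acyl group keeps ring B electron-poor in the two steps that need it. Its removal must be an acyl transfer at neutrality that leaves the Si–O bond at C7 and the centre C2 alone.

12 to 10 (through 11). Both C–O bonds of the C4 carbonyl are replaced by C–H. This is the strategic cut. No compound before 12 can racemise by ring opening, and ring C becomes a cyclic benzylic ether that a stereospecific substitution can close. The forward step must oxidise C4–H and not C2–H, stop at the ketone and leave C2 untouched.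

10 to 9. The O1–C2 bond is cut. Ring C then comes from an acyclic carbinol whose configuration is transferred with inversion. The gain is an open-chain 1,3-diarylpropanol. The forward step must be a clean SN2 displacement by the ring A phenol, so C2 must not ionise; the acetoxy group on ring B provides for this.

9 to 8. The C2–H bond is cut, which removes the only stereocentre. An aryl alkyl ketone is a favourable substrate for catalytic enantioselective reduction. The forward step must give the R carbinol in the presence of a free phenol, an aryl ester and a silyl ether.

8 to 7. The C3–H and C4–H bonds are cut, giving an enone. The gain is access by olefination. The forward step must hydrogenate C=C without reducing the aryl ketone.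

7 to 2 and 6. The C3=C4 bond is cut. This joins the ring A aldehyde and a ring B keto ylide under neutral conditions. The base-labile silyl ether and acetate can therefore already be in their final places, the ortho-hydroxyl needs no protection, and no protecting group is changed later. The forward step must tolerate the free phenol and give the E alkene (not essential, since the alkene is then saturated).

6 to 4 to 3 (through 5). The C–P bond and then the C–Br bond are cut. The ylide is traced to a purchased methyl ketone by quaternisation and α-bromination. The forward steps must brominate once and at the methyl group only.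

2 to 1. The O–Si bond at the 4-oxygen (the future O7) is cut. The forward step relies on the 2-hydroxyl being held in a hydrogen bond to the formyl group, so that only the 4-hydroxyl is silylated.

## Other disconnections considered

Alternative 1: The cut is the aryl–oxygen bond O1–C8a of ring C.
- **Forward key step:** (1S,3S)-1-[2-bromo-4-(triisopropylsilyloxy)phenyl]-3-[4-(geranyloxy)phenyl]propane-1,3-diol A1 would undergo an intramolecular Ullmann-type etherification (CuI, monovalent copper, with 1,10-phenanthroline and Cs2CO3). The hydroxyl on the carbon bearing ring B attacks the brominated carbon and closes ring C as the (2S,4S)-flavan-4-ol A2. The other hydroxyl could only close a four-membered ring and stays free.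
- **In favour:** The C2–O bond is never broken, so the configuration is retained and the electron-rich, geranyloxy-substituted ring B does no harm. Here the alternative is better than the chosen plan, which must keep ring B electron-poor for its SN2 closure. The following oxidation of A2 to 15 is an alcohol oxidation, more dependable than a C–H oxidation and compatible with the diene; this too is better.
- **Against:** The carbinol centre at C4 of A1 is built only to be destroyed, yet A1 still needs full control at the other carbinol, which calls for a reagent-controlled carbonyl reduction on the way to A1. The coupling needs hot carbonate base, which endangers an aryl silyl ether. The bromide sits on an electron-rich ring and should react slowly, and a secondary benzylic alkoxide on copper can lose β-hydride.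
- **Comparison:** On structure the plans are equal, since both close ring C at O1. On mechanism the alternative trades a well-behaved redox condensation for a demanding metal-mediated C–O coupling. On step economy the alternative is ahead, with roughly seven or eight operations against eleven.

Alternative 2: The cut is the C3–C4 bond.
- **Forward key step:** The 2-lithio derivative (n-BuLi) of 2-[2-(methoxymethoxy)-4-(triisopropylsilyloxy)phenyl]-1,3-dithiane A3, an acyl-anion equivalent of C4, would open (S)-2-[4-(geranyloxy)phenyl]oxirane A4 at its methylene carbon. This gives the R carbinol A5; the descriptor changes only because the ranking of the substituents changes. No ring of the target is closed.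
- **In favour:** It is convergent, the side chain is tolerated from the start, and C4 arrives at the ketone oxidation level so that no C–H oxidation is needed. In convergence it equals the chosen plan; in the way C4 is oxidised it is better.
- **Against:** A 2-aryl-2-lithiodithiane with an ortho substituent is a hindered nucleophile. A para-alkoxy styrene oxide tends to open at the benzylic carbon or to rearrange once lithium salts are present. Three further operations are needed to reach 15, and each is delicate:
  - acetal removal by acid beside an ionisable para-alkoxybenzylic alcohol and an allylic ether;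
  - a Mitsunobu inversion at a carbinol carrying an electron-rich ring, the case in which ionisation erodes the configuration;
  - dithiane cleavage by thiophilic or oxidising reagents beside two trisubstituted alkenes.
  
  If the dithiane were hydrolysed before ring closure, β-elimination of water would become possible and the stereocentre would be lost.
- **Comparison:** The step count would be about that of the chosen plan. Mechanistically the weak point is the same SN2 ring closure, here under less favourable electronic conditions.

Alternative 3: The cut is the C2–C1′ bond.
- **Forward key step:** 4-(Geranyloxy)phenylboronic acid A7 would add to C2 of 7-(triisopropylsilyloxy)chromone A6 under [Rh(OH)(cod)]2 (monovalent rhodium) and a chiral diene ligand, an asymmetric conjugate arylation of the Hayashi–Miyaura type. This forms the C–C bond and sets C2 in one step. The product A8 is identical with 15, so only the desilylation of step 11 would remain.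
- **In favour:** It is by far the shortest plan (about five operations against eleven) and it is convergent. The stereocentre comes from a catalyst, and no oxidant endangers the diene. In step economy and convergence this alternative is clearly better than the chosen plan.
- **Against:** The silyloxy group para to the carbonyl makes A6 an electron-rich, sluggish acceptor. The new centre is created as part of a β-aryloxy ketone, beside aqueous base and a metal enolate, where reversible ring opening can lower the enantiomeric purity. Protodeboronation of the electron-rich A7 competes. The enantioselectivity rests on one ligand-controlled step with no later chance to upgrade it.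
- **Comparison:** On structure the alternative goes straight to the oxidation level of the target, whereas the chosen plan approaches it from the flavan. On mechanism the chosen plan fixes C2 by two stereospecific events before any carbonyl exists, which is more conservative. On step economy the alternative wins.

Key step: step 8

Remark on the chemistry: 4-acetylphenyl acetate (3), the O-acetate of 4′-hydroxyacetophenone, is taken as a purchased starting material. The ranking O1 > C1′ > C3 > H holds at C2 from 9 to 16, so the S centre of 10, 12 and 16 requires the R carbinol 9 when the ring closes with inversion.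

## Steps

Step 1
Reactants: 1 2,4-dihydroxybenzaldehyde
Product: 2 2-hydroxy-4-(triisopropylsilyloxy)benzaldehyde
Conditions: TIPSCl (1.05 equiv), imidazole (1.2 equiv), CH2Cl2, 0 °C to rt
Reagents that add atoms: chlorotriisopropylsilane (TIPSCl), CC(C)[Si](Cl)(C(C)C)C(C)C
Why: Regioselective O-silylation of a phenol; the 2-hydroxyl is held in a hydrogen bond to the formyl group and is flanked by it, so the bulky silyl chloride should take only the more acidic, unhindered 4-hydroxyl.

Step 2
Reactants: 3 4-acetylphenyl acetate
Product: 4 4-(2-bromoacetyl)phenyl acetate
Conditions: CuBr2 (2.0 equiv), EtOAc/CHCl3 (1:1), reflux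
Reagents that add atoms: copper dibromide CuBr2, Br[Cu]Br
Why: α-Bromination of an aryl methyl ketone through its enol with CuBr2 (divalent copper) as a mild bromine source; a second bromination should be slow because the bromo ketone enolises less readily, and the acetoxy-deactivated ring should not be brominated.

Step 3
Reactants: 4 4-(2-bromoacetyl)phenyl acetate
Product: 6 4-[2-(triphenyl-λ5-phosphanylidene)acetyl]phenyl acetate, via phosphonium bromide 5 (not isolated)
Conditions: PPh3 (1.0 equiv), CH2Cl2, rt; then Et3N (1.1 equiv), 0 °C; water wash
Reagents that add atoms: triphenylphosphine, c1ccc(cc1)P(c1ccccc1)c1ccccc1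
Why: SN2 quaternisation of the phosphine by the phenacyl bromide, then deprotonation of the acidic phosphonium salt to the acyl-stabilised ylide (preparation of a Wittig reagent); the tertiary amine cannot acylate and should leave the aryl acetate intact.

Step 4
Reactants: 2 2-hydroxy-4-(triisopropylsilyloxy)benzaldehyde, 6 4-[2-(triphenyl-λ5-phosphanylidene)acetyl]phenyl acetate
Product: 7 4-[(2E)-3-[2-hydroxy-4-(triisopropylsilyloxy)phenyl]prop-2-enoyl]phenyl acetate
Conditions: toluene, 80 °C
Reagents that add atoms: none
Why: Wittig olefination of an aromatic aldehyde with a keto-stabilised ylide, (E)-selective as is usual for stabilised ylides; the medium is neutral, so the silyl ether, the aryl acetate and the free phenol should pass unchanged, which a base-mediated aldol condensation would not allow.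

Step 5
Reactants: 7 4-[(2E)-3-[2-hydroxy-4-(triisopropylsilyloxy)phenyl]prop-2-enoyl]phenyl acetate
Product: 8 4-[3-[2-hydroxy-4-(triisopropylsilyloxy)phenyl]propanoyl]phenyl acetate
Conditions: H2 (1 atm), Pd/C (5 mol% Pd), Ph2S (cat.), EtOAc, rt
Reagents that add atoms: none
Why: Heterogeneous catalytic hydrogenation of the enone C=C bond; the sulfide-moderated palladium on carbon should leave the aryl ketone, the aryl acetate and the silyl ether alone, and there is no benzylic ether to lose.

Step 6
Reactants: 8 4-[3-[2-hydroxy-4-(triisopropylsilyloxy)phenyl]propanoyl]phenyl acetate
Product: 9 4-[(1R)-1-hydroxy-3-[2-hydroxy-4-(triisopropylsilyloxy)phenyl]propyl]phenyl acetate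
Conditions: (S)-Me-CBS (0.2 equiv), BH3·SMe2 (2.2 equiv), THF, −20 °C; MeOH quench
Reagents that add atoms: none
Why: Corey–Bakshi–Shibata reduction; the ketone binds to the ring boron of the (S)-oxazaborolidine with its aryl group away from the catalyst, and the nitrogen-bound borane delivers hydride to the Si face, which should give the R carbinol. One equivalent of borane is taken up by the phenol as an aryloxyborane and released again by the methanol quench; the aryl acetate should not be reduced at this temperature.

Step 7
Reactants: 9 4-[(1R)-1-hydroxy-3-[2-hydroxy-4-(triisopropylsilyloxy)phenyl]propyl]phenyl acetate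
Product: 10 4-[(2S)-7-(triisopropylsilyloxy)-3,4-dihydro-2H-chromen-2-yl]phenyl acetate [(S)-4′-acetoxy-7-(triisopropylsilyloxy)flavan]
Conditions: PPh3 (1.3 equiv), DIAD (1.3 equiv), THF (0.02 M), 0 °C to rt
Reagents that add atoms: none
Why: Intramolecular Mitsunobu etherification (6-exo-tet SN2); the ring A phenol displaces the alkoxyphosphonium group at the benzylic carbon with inversion, turning the R carbinol into the S flavan. The acetoxy group keeps ring B electron-poor, so ionisation to a benzylic cation, the usual source of racemisation in such closures, should not compete.

Step 8
Reactants: 10 4-[(2S)-7-(triisopropylsilyloxy)-3,4-dihydro-2H-chromen-2-yl]phenyl acetate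
Product: 12 4-[(2S)-4-oxo-7-(triisopropylsilyloxy)-3,4-dihydro-2H-chromen-2-yl]phenyl acetate [(S)-4′-acetoxy-7-(triisopropylsilyloxy)flavanone], via flavan-4-ol 11 (not isolated)
Conditions: DDQ (0.2 equiv), LiClO4 (0.1 M), AcOH (5 equiv), MeCN/H2O (9:1), graphite felt anode, Pt cathode, divided cell (Nafion membrane), about +1.0 V vs Ag/AgCl, about 4 F/mol, rt
Reagents that add atoms: water, O
Why: Anodically regenerated DDQ forms a charge-transfer complex with ring A, the only electron-rich arene of 10, and abstracts hydride (or an electron, a proton and a second electron) from C4–H, giving a benzylic cation stabilised as a quinone-methide-type oxocarbenium ion by the C7 silyloxy group (para to C4a) and by O1 (ortho). Water captures this cation to give the flavan-4-ol 11, whose remaining C4–H is abstracted in the same way to give the aryl ketone 12; the hydroquinone is re-oxidised at the carbon anode below the potential of ring A, and the protons cross the membrane and leave as dihydrogen at the cathode. The closest known reaction type is the DDQ-mediated benzylic oxidation of alkoxy-activated chromans and tetralins to aryl ketones, with chemical or anodic regeneration of the quinone. No ring is closed and no stereocentre is created, so there is no mode of closure and no controlling element to name; the S configuration at C2 is carried through. The selectivity needed is C4–H over C2–H: C4 is a doubly oxygen-activated (2,4-dioxygenated) benzylic position of the donor ring, whereas C2–H is benzylic only to the acetoxy-deactivated ring B and lies next to an oxygen whose lone pair is engaged with ring A. The reaction should stop at 12 because the new carbonyl deactivates ring A, and the low stationary quinone concentration with the high water content should suppress proton loss from the cation and dehydrogenation towards flavone or flavylium species. The acetic acid keeps the medium mildly acidic, so that the β-aryloxy ketone does not open and the silyl ether is not attacked.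

Step 9
Reactants: 12 4-[(2S)-4-oxo-7-(triisopropylsilyloxy)-3,4-dihydro-2H-chromen-2-yl]phenyl acetate
Product: 13 (2S)-2-(4-hydroxyphenyl)-7-(triisopropylsilyloxy)-2,3-dihydro-4H-chromen-4-one
Conditions: immobilised Burkholderia cepacia lipase, n-BuOH (5 equiv), THF, 40 °C
Reagents that add atoms: none
Why: Lipase-catalysed alcoholysis (transesterification) of a phenolic acetate, a reaction type established for 4′-acetates of flavanones; it runs at neutrality in an organic solvent, so no enolate can form at C3 and nothing nucleophilic enough to attack the C7 silyl ether is present.

Step 10
Reactants: 13 (2S)-2-(4-hydroxyphenyl)-7-(triisopropylsilyloxy)-2,3-dihydro-4H-chromen-4-one, 14 geraniol [(2E)-3,7-dimethylocta-2,6-dien-1-ol]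
Product: 15 (2S)-2-[4-[(2E)-3,7-dimethylocta-2,6-dien-1-yl]oxyphenyl]-7-(triisopropylsilyloxy)-2,3-dihydro-4H-chromen-4-one
Conditions: PPh3 (1.5 equiv), DIAD (1.5 equiv), THF, 0 °C to rt
Reagents that add atoms: none
Why: Intermolecular Mitsunobu etherification of a phenol (pKa about 10) with a primary allylic alcohol; direct SN2 at the unhindered CH2 should prevail over SN2′ attack at the fully substituted C3, and the (E)-alkene is not touched. The only base present is the hydrazide anion, which the phenol quenches, so ring C should not open.

Step 11
Reactants: 15 (2S)-2-[4-[(2E)-3,7-dimethylocta-2,6-dien-1-yl]oxyphenyl]-7-(triisopropylsilyloxy)-2,3-dihydro-4H-chromen-4-one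
Product: 16 (2S)-2-[4-[(2E)-3,7-dimethylocta-2,6-dien-1-yl]oxyphenyl]-7-hydroxy-2,3-dihydro-4H-chromen-4-one (CNP0302343.1)
Conditions: HF·pyridine, pyridine, THF, 0 °C to rt
Reagents that add atoms: none
Why: Fluoride-mediated cleavage of an aryl silyl ether, fast here because the departing phenoxide is para to the carbonyl; the pyridine-buffered medium is neither basic enough to open ring C nor acidic enough to ionise the geranyl ether, so C2 and the (E)-alkene should be retained.

## Compound list

1 | 2,4-dihydroxybenzaldehyde | O=Cc1ccc(O)cc1O | starting material
2 | 2-hydroxy-4-(triisopropylsilyloxy)benzaldehyde | O=Cc1ccc(O[Si](C(C)C)(C(C)C)C(C)C)cc1O | intermediate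
3 | 4-acetylphenyl acetate (4′-acetoxyacetophenone) | CC(=O)Oc1ccc(C(C)=O)cc1 | starting material
4 | 4-(2-bromoacetyl)phenyl acetate | CC(=O)Oc1ccc(C(=O)CBr)cc1 | intermediate
5 | [2-(4-acetoxyphenyl)-2-oxoethyl]triphenylphosphonium bromide | CC(=O)Oc1ccc(C(=O)C[P+](c2ccccc2)(c2ccccc2)c2ccccc2)cc1.[Br-] | intermediate
6 | 4-[2-(triphenyl-λ5-phosphanylidene)acetyl]phenyl acetate | CC(=O)Oc1ccc(C(=O)C=P(c2ccccc2)(c2ccccc2)c2ccccc2)cc1 | intermediate
7 | 4-[(2E)-3-[2-hydroxy-4-(triisopropylsilyloxy)phenyl]prop-2-enoyl]phenyl acetate | CC(=O)Oc1ccc(C(=O)/C=C/c2ccc(O[Si](C(C)C)(C(C)C)C(C)C)cc2O)cc1 | intermediate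
8 | 4-[3-[2-hydroxy-4-(triisopropylsilyloxy)phenyl]propanoyl]phenyl acetate | CC(=O)Oc1ccc(C(=O)CCc2ccc(O[Si](C(C)C)(C(C)C)C(C)C)cc2O)cc1 | intermediate
9 | 4-[(1R)-1-hydroxy-3-[2-hydroxy-4-(triisopropylsilyloxy)phenyl]propyl]phenyl acetate | CC(=O)Oc1ccc([C@H](O)CCc2ccc(O[Si](C(C)C)(C(C)C)C(C)C)cc2O)cc1 | intermediate
10 | 4-[(2S)-7-(triisopropylsilyloxy)-3,4-dihydro-2H-chromen-2-yl]phenyl acetate, (S)-4′-acetoxy-7-(triisopropylsilyloxy)flavan | CC(=O)Oc1ccc([C@@H]2CCc3ccc(O[Si](C(C)C)(C(C)C)C(C)C)cc3O2)cc1 | intermediate
11 | 4-[(2S)-4-hydroxy-7-(triisopropylsilyloxy)-3,4-dihydro-2H-chromen-2-yl]phenyl acetate, both C4 epimers | CC(=O)Oc1ccc([C@@H]2CC(O)c3ccc(O[Si](C(C)C)(C(C)C)C(C)C)cc3O2)cc1 | intermediate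
12 | 4-[(2S)-4-oxo-7-(triisopropylsilyloxy)-3,4-dihydro-2H-chromen-2-yl]phenyl acetate, (S)-4′-acetoxy-7-(triisopropylsilyloxy)flavanone | CC(=O)Oc1ccc([C@@H]2CC(=O)c3ccc(O[Si](C(C)C)(C(C)C)C(C)C)cc3O2)cc1 | intermediate
13 | (2S)-2-(4-hydroxyphenyl)-7-(triisopropylsilyloxy)-2,3-dihydro-4H-chromen-4-one | Oc1ccc([C@@H]2CC(=O)c3ccc(O[Si](C(C)C)(C(C)C)C(C)C)cc3O2)cc1 | intermediate
14 | geraniol, (2E)-3,7-dimethylocta-2,6-dien-1-ol | CC(C)=CCC/C(C)=C/CO | starting material
15 | (2S)-2-[4-[(2E)-3,7-dimethylocta-2,6-dien-1-yl]oxyphenyl]-7-(triisopropylsilyloxy)-2,3-dihydro-4H-chromen-4-one | CC(C)=CCC/C(C)=C/COc1ccc([C@@H]2CC(=O)c3ccc(O[Si](C(C)C)(C(C)C)C(C)C)cc3O2)cc1 | intermediate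
16 | (2S)-2-[4-[(2E)-3,7-dimethylocta-2,6-dien-1-yl]oxyphenyl]-7-hydroxy-2,3-dihydro-4H-chromen-4-one (CNP0302343.1) | CC(C)=CCC/C(C)=C/COc1ccc([C@@H]2CC(=O)c3ccc(O)cc3O2)cc1 | target

## Step count and least certain steps

Total step count: 11. Longest linear sequence: 10 steps (steps 2 to 11, from 3 to 16); step 1 is a one-step side branch that joins at step 4.

Step 8 (key step). The most likely failures are:
- proton loss from the C4 cation faster than capture by water, followed by further dehydrogenation towards a flavylium system, which would destroy C2;
- competing hydride loss from C2–H;
- direct anodic oxidation of ring A with oxidative coupling, if the potential drifts upward as the mediator is consumed.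

Fallback: the oxidation is divided into two chemical operations that set out from 10 and return at 12. Stoichiometric DDQ (1.1 equiv) in CH2Cl2 over pH 7 aqueous buffer at 0 °C should stop at the flavan-4-ol 11, which is isolated this time as its C4 epimers. Dess–Martin periodinane in NaHCO3-buffered CH2Cl2 then oxidises the benzylic alcohol to 12. Hydride abstraction is needed only once, and the second oxidation proceeds by ligand exchange at iodine, which cannot attack C2–H or dehydrogenate ring C. No compound beyond the list arises (F0).

Step 7. The alkoxyphosphonium ion may partly ionise, lowering the enantiomeric purity, and elimination towards a styrene or intermolecular etherification may compete with ring closure. Fallback: it sets out from 8 and returns at 10, bypassing 9 (so it also covers insufficient selectivity in step 6). Acid-catalysed cyclodehydration (p-TsOH cat., toluene, removal of water) should give 4-[7-(triisopropylsilyloxy)-4H-chromen-2-yl]phenyl acetate F1. Asymmetric hydrogenation of its enol ether C2=C3 bond with a cationic iridium phosphine–oxazoline catalyst, [Ir(cod)(PHOX)]BArF (monovalent iridium), H2 (50 bar), CH2Cl2, is a known reaction type for 2-aryl-4H-chromenes. With the ligand enantiomer chosen for the S product it would set C2 by catalyst control instead of by inversion.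

Step 9. The acyl transfer may be too slow if the substrate fits the enzyme poorly. Chemical substitutes such as carbonate or acetate in methanol risk losing the activated C7 silyl group or opening ring C. Fallback: the ester is exchanged before the carbonyl exists, setting out from 10 and returning at 13.
- Hydrazinolysis (N2H4·H2O, THF, 0 °C), harmless to a flavan, gives (2S)-2-(4-hydroxyphenyl)-7-(triisopropylsilyloxy)-3,4-dihydro-2H-chromene F2.
- Boc2O with DMAP (cat.) in CH2Cl2 gives tert-butyl 4-[(2S)-7-(triisopropylsilyloxy)-3,4-dihydro-2H-chromen-2-yl]phenyl carbonate F3, which keeps ring B electron-poor.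
- The oxidation of step 8 gives tert-butyl 4-[(2S)-4-oxo-7-(triisopropylsilyloxy)-3,4-dihydro-2H-chromen-2-yl]phenyl carbonate F4.
- Acidolysis (TFA, CH2Cl2, 0 °C, with 1,3-dimethoxybenzene as cation trap) releases 13. Neither the silyl ether nor the β-aryloxy ketone is sensitive to these conditions.

Step 10. Substitution with allylic transposition (SN2′) may compete, and alkylation of the hydrazide may take over if the phenol reacts slowly. Fallback: it sets out from 13 and 14 and returns at 15. Geraniol 14 is converted with PBr3 (Et2O, −10 °C) into geranyl bromide F5. Phenol 13 is then alkylated in a Williamson etherification (K2CO3, 1.1 equiv, acetone, rt), in which the primary allylic bromide reacts by direct SN2. The price is exposure of the β-aryloxy ketone and of the C7 silyl ether to a weak heterogeneous base, so the enantiomeric purity of 15 would have to be checked after this variant.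

## Further compounds

F0 | step 8 | none | none
F1 | step 7 | 4-[7-(triisopropylsilyloxy)-4H-chromen-2-yl]phenyl acetate | CC(=O)Oc1ccc(C2=CCc3ccc(O[Si](C(C)C)(C(C)C)C(C)C)cc3O2)cc1
F2 | step 9 | (2S)-2-(4-hydroxyphenyl)-7-(triisopropylsilyloxy)-3,4-dihydro-2H-chromene | Oc1ccc([C@@H]2CCc3ccc(O[Si](C(C)C)(C(C)C)C(C)C)cc3O2)cc1
F3 | step 9 | tert-butyl 4-[(2S)-7-(triisopropylsilyloxy)-3,4-dihydro-2H-chromen-2-yl]phenyl carbonate | CC(C)(C)OC(=O)Oc1ccc([C@@H]2CCc3ccc(O[Si](C(C)C)(C(C)C)C(C)C)cc3O2)cc1
F4 | step 9 | tert-butyl 4-[(2S)-4-oxo-7-(triisopropylsilyloxy)-3,4-dihydro-2H-chromen-2-yl]phenyl carbonate | CC(C)(C)OC(=O)Oc1ccc([C@@H]2CC(=O)c3ccc(O[Si](C(C)C)(C(C)C)C(C)C)cc3O2)cc1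
F5 | step 10 | geranyl bromide, (2E)-1-bromo-3,7-dimethylocta-2,6-diene | CC(C)=CCC/C(C)=C/CBr
A1 | alternative 1 | (1S,3S)-1-[2-bromo-4-(triisopropylsilyloxy)phenyl]-3-[4-(geranyloxy)phenyl]propane-1,3-diol | CC(C)=CCC/C(C)=C/COc1ccc([C@@H](O)C[C@H](O)c2ccc(O[Si](C(C)C)(C(C)C)C(C)C)cc2Br)cc1
A2 | alternative 1 | (2S,4S)-4′-O-geranyl-7-O-triisopropylsilyl-flavan-4-ol | CC(C)=CCC/C(C)=C/COc1ccc([C@@H]2C[C@H](O)c3ccc(O[Si](C(C)C)(C(C)C)C(C)C)cc3O2)cc1
A3 | alternative 2 | 2-[2-(methoxymethoxy)-4-(triisopropylsilyloxy)phenyl]-1,3-dithiane | COCOc1cc(O[Si](C(C)C)(C(C)C)C(C)C)ccc1C1SCCCS1
A4 | alternative 2 | (S)-2-[4-(geranyloxy)phenyl]oxirane | CC(C)=CCC/C(C)=C/COc1ccc([C@H]2CO2)cc1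
A5 | alternative 2 | (R)-1-[4-(geranyloxy)phenyl]-2-[2-[2-(methoxymethoxy)-4-(triisopropylsilyloxy)phenyl]-1,3-dithian-2-yl]ethanol | CC(C)=CCC/C(C)=C/COc1ccc([C@H](O)CC2(c3ccc(O[Si](C(C)C)(C(C)C)C(C)C)cc3OCOC)SCCCS2)cc1
A6 | alternative 3 | 7-(triisopropylsilyloxy)chromone | O=c1ccoc2cc(O[Si](C(C)C)(C(C)C)C(C)C)ccc12
A7 | alternative 3 | 4-(geranyloxy)phenylboronic acid | CC(C)=CCC/C(C)=C/COc1ccc(B(O)O)cc1
A8 | alternative 3 | (S)-4′-O-geranyl-7-O-triisopropylsilyl-flavanone (identical with 15) | CC(C)=CCC/C(C)=C/COc1ccc([C@@H]2CC(=O)c3ccc(O[Si](C(C)C)(C(C)C)C(C)C)cc3O2)cc1
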